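All runs come from a simulation for substances that don't exist.

If each X takes one G and keeps it, then the reacted part of G is what sits in E plus a capped share, so I need E and that share.

| flask | G | Q | X | remark | time |
|---|---|---|---|---|---|
| grey | 0.80 M | 0.72 M | 0.011 M | run made earlier |  |
| blue | 0.80 M | 0.72 M | 0.024 M | run made earlier |  |
| flask | 0.80 M | 0.720 M | 0.0160 M |  | 15 min |

| run | time / min | E / % | G / % |
|---|---|---|---|
| grey | 3.00 | 53.5 | 46.5 |
| grey | 6.00 | 51.6 | 48.2 |
| grey | 10.0 | 50.3 | 48.5 |
| grey | 12.0 | 49.7 | 49.0 |
| grey | 15.0 | 48.3 | 50.0 |
| blue | 1.33 | 47.7 | 47.7 |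
| blue | 2.50 | 51.2 | 44.4 |
| blue | 4.00 | 51.8 | 45.3 |
| blue | 8.00 | 50.6 | 46.8 |
| blue | 15.0 | 48.1 | 48.6 |

(readings scatter by 0.5 percentage points)

- average number of monomer units in a chain (unreacted monomers counted as chains of one) at 15 min
- part of the G that has reacted at 15 min

- each monomer carries two end groups and X one, which caps an end: a chain counts once for every two ends that are left, dead ends included; the units are half of the end groups of the two monomers charged
- what has gone from G into another species counts as reacted, even if it can come back

Grey and blue differ in X by a factor of 2.18, yet at 15 min E reads 48.3 % and 48.1 %, a gap inside the scatter. The flask has more X than grey and less than blue, so I take their mean, 48.2 % of the G charged. The capped share, X charged over G charged, is 2.00 % in the flask, which makes c 50.2 %. Each link removes two ends and a cap removes none, so by a Carothers count, with Q at 0.900 of G, the chain length is 2.03.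

The weak link is one-for-one. At 15 min the part of G not found in E or G is 1.7 percentage points in grey and 3.3 points in blue, against shares of 1.37 % and 3.00 %. But each gap holds the scatter of two readings. Averaged over each whole run, the gaps are 0.88 points and 3.6 points, and their sum over the sum of the shares reads 1.01 G per X, so I keep my share.

The forecast gives 2.03 and 50.4 %, on the ground that “X caps G about one-for-one, possibly with a small extra loss”, and its c stands 0.2 points above mine.

The flask gives 2.04 and 50.5 %.

    G + Q ⇌ E (K = 4.10 L mol⁻¹, k = 1.97 L mol⁻¹ min⁻¹)
    G + X → J (k = 170 L mol⁻¹ min⁻¹)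
    Q → L (k = 0.0235 min⁻¹)

In the flask J stands at 2.00 % at 1.50 min, with X at 0 %, and still at 2.00 % at 15.0 min. Taking the capped share from c leaves 48.5 %, and E stands at 48.5 %. Moved alone, Q has to reach 0.638 M or 0.811 M for c to shift by 4 points.

In a neighbouring flask with 1.8 M of Q, and G and X as charged here, the share is still 2.00 %, so c should stand that far above E. It gives c 78.1 %, E 76.1 % and J 2.00 %.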